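**Strategy.** Everything rests on opening the cyclohexenone ring between its carbonyl carbon C1 and the methyl-bearing carbon C2. The tetrasubstituted C2=C3 double bond, with ring carbon C1 and the side chain on C3 trans to each other and C3 flanked by the gem-dimethyl carbon C4, is read as an alkyne that has taken up two carbon groups anti. A palladium-catalysed anti-selective alkylative cyclisation therefore joins 4,4-dimethylhept-5-ynal (fragment 1) with the primary alkylborane made in the flask from the dioxane-bearing 1,3-diene (fragment 2): the C1–C2 ring bond and the C3–side-chain bond form in one operation. Oxidation then gives the enone. The dioxane stereocentres come from (R)-linalool and a crotylboration.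

Key step: step 18

Remark: ring labels are cyclohexenone C1 (carbonyl), C2 (CMe), C3 (side chain), C4 (CMe2) and dioxane O1, O2, C3 (CH), C6 (quaternary); commercial (R)-(−)-linalool of high enantiomeric purity is assumed, and material from its minor enantiomer becomes a diastereomer in step 8 and is removed by chromatography.

## Fragment 1: 4,4-dimethylhept-5-ynal

Step 1
Reactants: 1 2,2-dimethylpent-4-enal
Product: 2 1,1-dibromo-3,3-dimethylhexa-1,5-diene
Conditions: CBr4, PPh3, CH2Cl2, 0 °C
Reagents that add atoms: carbon tetrabromide, BrC(Br)(Br)Br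
Why: Corey–Fuchs dibromo-olefination of a non-enolisable aldehyde, with no stereocentre formed.

Step 2
Reactants: 2 1,1-dibromo-3,3-dimethylhexa-1,5-diene
Product: 4 4,4-dimethylhept-1-en-5-yne, via lithium alkynide 3 (not isolated)
Conditions: n-BuLi (2.1 equiv), THF, −78 °C → rt; then MeI, −78 °C → rt
Reagents that add atoms: iodomethane, CI
Why: Second stage of the Corey–Fuchs sequence (Br/Li exchange, 1,2-shift to the alkyne, deprotonation), with C-methylation of the lithium alkynide in the same flask.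

Step 3
Reactants: 4 4,4-dimethylhept-1-en-5-yne
Product: 6 4,4-dimethylhept-5-yn-1-ol, via alkylborane 5 (not isolated)
Conditions: 9-BBN, THF, 0 °C → rt; then NaOH, H2O2, 0 °C
Reagents that add atoms: hydrogen peroxide, OO
Why: Anti-Markovnikov hydroboration–oxidation, in which 9-BBN should react with the terminal alkene much faster than with the hindered internal alkyne.

Step 4
Reactants: 6 4,4-dimethylhept-5-yn-1-ol
Product: 7 4,4-dimethylhept-5-ynal
Conditions: Dess–Martin periodinane, CH2Cl2, 0 °C → rt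
Reagents that add atoms: none
Why: Dess–Martin oxidation of a primary alcohol to the aldehyde, leaving the alkyne untouched.

## Fragment 2: the dioxane diene

Step 5
Reactants: 8 (R)-(−)-linalool
Product: 10 (3R)-3,7-dimethyloct-6-ene-1,3-diol, via bis-boron adduct 9 (not isolated)
Conditions: 9-BBN (2.2 equiv), THF, 0 °C → rt; then NaOH, H2O2, 0 °C
Reagents that add atoms: hydrogen peroxide, OO
Why: Hydroboration–oxidation in which 9-BBN selects the monosubstituted vinyl group over the trisubstituted alkene, the chiral-pool tertiary carbinol being untouched.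

Step 6
Reactants: 10 (3R)-3,7-dimethyloct-6-ene-1,3-diol
Product: 12 (2R)-2-methyl-2-(4-methylpent-3-en-1-yl)oxetane, via monotosylate 11 (not isolated)
Conditions: n-BuLi (1.0 equiv), THF, 0 °C; TsCl (1.0 equiv); then n-BuLi (1.0 equiv), 0 → 60 °C
Reagents that add atoms: none
Why: One-pot monotosylation and intramolecular Williamson etherification (4-exo-tet) of the 1,3-diol, which does not break the C–O bond at the tertiary stereocentre and so retains its configuration.

Step 7
Reactants: 12 (2R)-2-methyl-2-(4-methylpent-3-en-1-yl)oxetane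
Product: 14 3-[(2R)-2-methyloxetan-2-yl]propanal, via ozonide 13 (not isolated)
Conditions: O3, CH2Cl2, −78 °C; then PPh3, → rt
Reagents that add atoms: ozone, [O-][O+]=O
Why: Ozonolysis with reductive work-up cleaves the only C=C bond, the oxetane being inert.

Step 8
Reactants: 14 3-[(2R)-2-methyloxetan-2-yl]propanal
Product: 16 (3R,4R)-3-methyl-6-[(2R)-2-methyloxetan-2-yl]hex-1-en-4-ol, via borinate 15 (not isolated)
Conditions: cis-but-2-ene, KOt-Bu, n-BuLi, THF, −78 → −45 °C; (−)-Ipc2BOMe [from (+)-α-pinene]; BF3·OEt2; 14, −78 °C; then NaOH, H2O2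
Reagents that add atoms: (Z)-crotyldiisopinocampheylborane, made in the flask from cis-but-2-ene (C/C=C\C), C/C=C\CB([C@@H]1C[C@@H]2C[C@H]([C@H]1C)C2(C)C)[C@@H]1C[C@@H]2C[C@H]([C@H]1C)C2(C)C
Why: Brown asymmetric crotylboration, in which the (Z)-crotyl group reacts through a chair Zimmerman–Traxler transition state to give the syn adduct and the Ipc2B group sets the (3R,4R) configuration under reagent control.

Step 9
Reactants: 16 (3R,4R)-3-methyl-6-[(2R)-2-methyloxetan-2-yl]hex-1-en-4-ol
Product: 17 (3R,4R)-3-methyl-6-[(2R)-2-methyloxetan-2-yl]hex-1-en-4-yl methanesulfonate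
Conditions: MsCl, Et3N, CH2Cl2, 0 °C
Reagents that add atoms: methanesulfonyl chloride, CS(=O)(=O)Cl
Why: Mesylation of the secondary alcohol with retention, which also prevents the hydroxyl from opening the oxetane to a tetrahydrofuran in step 10.

Step 10
Reactants: 17 (3R,4R)-3-methyl-6-[(2R)-2-methyloxetan-2-yl]hex-1-en-4-yl methanesulfonate
Product: 18 (3R,4R,7S)-7-hydroperoxy-9-hydroxy-3,7-dimethylnon-1-en-4-yl methanesulfonate
Conditions: H2O2 (anhydrous, in Et2O), Me3SiOTf (cat.), Et2O, −78 → 0 °C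
Reagents that add atoms: hydrogen peroxide, OO
Why: Lewis acid-promoted perhydrolysis of the 2,2-disubstituted oxetane, in which hydrogen peroxide should attack the activated tertiary carbon from the back side and so set the future dioxane C6 with inversion.

Step 11
Reactants: 18 (3R,4R,7S)-7-hydroperoxy-9-hydroxy-3,7-dimethylnon-1-en-4-yl methanesulfonate
Product: 19 2-[(3S,6S)-6-[(2R)-but-3-en-2-yl]-3-methyl-1,2-dioxan-3-yl]ethan-1-ol
Conditions: KOt-Bu (1.0 equiv), 18-crown-6, THF, 0 °C
Reagents that add atoms: none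
Why: Intramolecular alkylation of the hydroperoxide by the secondary mesylate (6-exo-tet SN2) closes the 1,2-dioxane and sets dioxane C3 by inversion, the more acidic OOH reacting in preference to the primary OH.

Step 12
Reactants: 19 2-[(3S,6S)-6-[(2R)-but-3-en-2-yl]-3-methyl-1,2-dioxan-3-yl]ethan-1-ol
Product: 22 (2S)-2-[(3S,6S)-6-(2-hydroxyethyl)-6-methyl-1,2-dioxan-3-yl]propanoic acid, via ozonide 20 (not isolated), via aldehyde 21 (not isolated)
Conditions: O3, CH2Cl2, −78 °C; Me2S, → rt; then NaClO2, NaH2PO4, 2-methylbut-2-ene, t-BuOH/H2O, 0 °C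
Reagents that add atoms: ozone, [O-][O+]=O; sodium chlorite, [Na+].[O-]Cl=O
Why: Ozonolysis of the terminal vinyl group followed by Pinnick oxidation of the crude aldehyde under buffered conditions that should not epimerise the α-stereocentre or touch the alcohol and peroxide.

Step 13
Reactants: 22 (2S)-2-[(3S,6S)-6-(2-hydroxyethyl)-6-methyl-1,2-dioxan-3-yl]propanoic acid
Product: 23 methyl (2S)-2-[(3S,6S)-6-(2-hydroxyethyl)-6-methyl-1,2-dioxan-3-yl]propanoate
Conditions: Me3SiCHN2, PhMe/MeOH, 0 °C
Reagents that add atoms: (trimethylsilyl)diazomethane, C[Si](C)(C)C=[N+]=[N-]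
Why: Methyl ester formation with a diazoalkane, selective for the carboxylic acid over the alcohol.

Step 14
Reactants: 23 methyl (2S)-2-[(3S,6S)-6-(2-hydroxyethyl)-6-methyl-1,2-dioxan-3-yl]propanoate
Product: 24 methyl (2S)-2-[(3S,6S)-6-methyl-6-(2-oxoethyl)-1,2-dioxan-3-yl]propanoate
Conditions: Dess–Martin periodinane, CH2Cl2, 0 °C → rt
Reagents that add atoms: none
Why: Dess–Martin oxidation of the primary alcohol under neutral conditions that the dialkyl peroxide should tolerate.

Step 15
Reactants: 24 methyl (2S)-2-[(3S,6S)-6-methyl-6-(2-oxoethyl)-1,2-dioxan-3-yl]propanoate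
Product: 26 methyl (2S)-2-[(3S,6S)-6-methyl-6-(3-oxopropyl)-1,2-dioxan-3-yl]propanoate, via enol ether 25 (not isolated)
Conditions: (MeOCH2)PPh3Cl, KN(SiMe3)2, THF, −78 → 0 °C; then 2 M HCl, THF, rt
Reagents that add atoms: (methoxymethyl)triphenylphosphonium chloride, COC[P+](c1ccccc1)(c1ccccc1)c1ccccc1.[Cl-]; water, O
Why: Wittig methoxymethylenation and acid hydrolysis of the enol ether give the one-carbon homologated aldehyde.

Step 16
Reactants: 26 methyl (2S)-2-[(3S,6S)-6-methyl-6-(3-oxopropyl)-1,2-dioxan-3-yl]propanoate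
Product: 27 methyl (2S)-2-[(3S,6R)-6-methyl-6-[(3E)-4-methyl-5-oxopent-3-en-1-yl]-1,2-dioxan-3-yl]propanoate
Conditions: Ph3P=C(Me)CHO, PhMe, 80 °C
Reagents that add atoms: 2-(triphenylphosphoranylidene)propanal, CC(C=O)=P(c1ccccc1)(c1ccccc1)c1ccccc1
Why: Wittig olefination with a stabilised ylide should give the (E)-2-methyl enal and so set the geometry of the trisubstituted double bond.

Step 17
Reactants: 27 methyl (2S)-2-[(3S,6R)-6-methyl-6-[(3E)-4-methyl-5-oxopent-3-en-1-yl]-1,2-dioxan-3-yl]propanoate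
Product: 28 methyl (2S)-2-[(3S,6R)-6-methyl-6-[(3E)-4-methylhexa-3,5-dien-1-yl]-1,2-dioxan-3-yl]propanoate
Conditions: MePPh3Br, KN(SiMe3)2, THF, −78 → 0 °C
Reagents that add atoms: methyltriphenylphosphonium bromide, C[P+](c1ccccc1)(c1ccccc1)c1ccccc1.[Br-]
Why: Wittig methylenation of the aldehyde, chemoselective over the methyl ester, gives the 1,3-diene.

## Union and completion

Step 18
Reactants: 28 methyl (2S)-2-[(3S,6R)-6-methyl-6-[(3E)-4-methylhexa-3,5-dien-1-yl]-1,2-dioxan-3-yl]propanoate (fragment 2); 7 4,4-dimethylhept-5-ynal (fragment 1)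
Product: 30 methyl (2S)-2-[(3S,6R)-6-[(3E)-6-(3-hydroxy-2,6,6-trimethylcyclohex-1-en-1-yl)-4-methylhex-3-en-1-yl]-6-methyl-1,2-dioxan-3-yl]propanoate (both carbinol epimers), via alkylborane 29 (not isolated)
Conditions: 9-BBN (1.05 equiv), THF, 0 °C → rt; MeOH; then 7 (1.3 equiv), Pd(PPh3)4 (5 mol%), THF/MeOH, 60 °C
Reagents that add atoms: none
Why: 9-BBN adds anti-Markovnikov to the terminal vinyl group of the diene (hydroboration) to give the primary homoallylic borane 29, and after methanol has destroyed residual B–H, zerovalent palladium binds the alkyne of 7 and the electron-rich alkyne complex attacks the hydrogen-bond-activated aldehyde through its methyl-bearing carbon on the face opposite to the metal, which leaves a cyclohexenyl-palladium bond at C3 (divalent palladium). Alkyl transfer from boron (assisted by the methoxide/alkoxide on palladium) and C(sp2)–C(sp3) reductive elimination then place the side chain on C3 and return zerovalent palladium. The closest known reaction type is the Pd/phosphine-catalysed anti-selective ("anti-Wacker") arylative, alkenylative and alkylative cyclisation of 5-alkynals with organoboron reagents, combined here with the in-flask alkylborane generation of a B-alkyl Suzuki–Miyaura coupling. The cyclohexene ring closes in the 6-endo-dig mode (new bond C1–C2, both alkyne carbons become ring atoms), helped by the gem-dimethyl group in the tether. The only new stereocentre, carbinol carbon C1, is not controlled and is erased in step 19, while the three existing stereocentres are remote from the reacting sites. The step needs endo rather than exo closure and anti rather than syn addition across the alkyne, and both follow from the outer-sphere attack on the coordinated internal alkyne, which puts C1 on C2 and the metal, hence the chain, on C3 on opposite sides of the new double bond; only the primary alkyl group of the 9-BBN derivative is transferred.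

Step 19
Reactants: 30 methyl (2S)-2-[(3S,6R)-6-[(3E)-6-(3-hydroxy-2,6,6-trimethylcyclohex-1-en-1-yl)-4-methylhex-3-en-1-yl]-6-methyl-1,2-dioxan-3-yl]propanoate
Product: 31 methyl (2S)-2-[(3S,6R)-6-methyl-6-[(3E)-4-methyl-6-(2,6,6-trimethyl-3-oxocyclohex-1-en-1-yl)hex-3-en-1-yl]-1,2-dioxan-3-yl]propanoate
Conditions: Dess–Martin periodinane, CH2Cl2, 0 °C → rt
Reagents that add atoms: none
Why: Dess–Martin oxidation of the allylic alcohol to the enone, in which both carbinol epimers converge on the target.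

## Compound list

1 | 2,2-dimethylpent-4-enal | C=CCC(C)(C)C=O | starting material
2 | 1,1-dibromo-3,3-dimethylhexa-1,5-diene | BrC(Br)=CC(C)(C)CC=C | intermediate
3 | lithium 3,3-dimethylhex-5-en-1-yn-1-ide | [Li]C#CC(C)(C)CC=C | intermediate (not isolated)
4 | 4,4-dimethylhept-1-en-5-yne | CC#CC(C)(C)CC=C | intermediate
5 | 9-(4,4-dimethylhept-5-yn-1-yl)-9-borabicyclo[3.3.1]nonane | CC#CC(C)(C)CCCB1C2CCCC1CCC2 | intermediate (not isolated)
6 | 4,4-dimethylhept-5-yn-1-ol | CC#CC(C)(C)CCCO | intermediate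
7 | 4,4-dimethylhept-5-ynal (fragment 1) | CC#CC(C)(C)CCC=O | intermediate
8 | (R)-(−)-linalool, (3R)-3,7-dimethylocta-1,6-dien-3-ol | CC(C)=CCC[C@@](C)(O)C=C | starting material
9 | bis-boron adduct of 8: O-(9-BBN) borinate of the tertiary alcohol with a 9-BBN group on C1, configuration at C3 as in 8 | CC(C)=CCC[C@@](C)(OB1C2CCCC1CCC2)CCB1C2CCCC1CCC2 | intermediate (not isolated)
10 | (3R)-3,7-dimethyloct-6-ene-1,3-diol | CC(C)=CCC[C@@](C)(O)CCO | intermediate
11 | (3R)-3-hydroxy-3,7-dimethyloct-6-en-1-yl 4-methylbenzenesulfonate | CC(C)=CCC[C@@](C)(O)CCOS(=O)(=O)c1ccc(C)cc1 | intermediate (not isolated)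
12 | (2R)-2-methyl-2-(4-methylpent-3-en-1-yl)oxetane | CC(C)=CCC[C@]1(C)CCO1 | intermediate
13 | 3,3-dimethyl-5-{2-[(2R)-2-methyloxetan-2-yl]ethyl}-1,2,4-trioxolane (ozonide, epimers at the trioxolane CH) | CC1(C)OC(CC[C@]2(C)CCO2)OO1 | intermediate (not isolated)
14 | 3-[(2R)-2-methyloxetan-2-yl]propanal | O=CCC[C@]1(C)CCO1 | intermediate
15 | diisopinocampheylborinate of 16 | C=C[C@@H](C)[C@H](OB([C@@H]1C[C@@H]2C[C@H]([C@H]1C)C2(C)C)[C@@H]1C[C@@H]2C[C@H]([C@H]1C)C2(C)C)CC[C@]1(C)CCO1 | intermediate (not isolated)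
16 | (3R,4R)-3-methyl-6-[(2R)-2-methyloxetan-2-yl]hex-1-en-4-ol | C=C[C@@H](C)[C@H](O)CC[C@]1(C)CCO1 | intermediate
17 | (3R,4R)-3-methyl-6-[(2R)-2-methyloxetan-2-yl]hex-1-en-4-yl methanesulfonate | C=C[C@@H](C)[C@H](OS(C)(=O)=O)CC[C@]1(C)CCO1 | intermediate
18 | (3R,4R,7S)-7-hydroperoxy-9-hydroxy-3,7-dimethylnon-1-en-4-yl methanesulfonate | C=C[C@@H](C)[C@H](OS(C)(=O)=O)CC[C@](C)(OO)CCO | intermediate
19 | 2-[(3S,6S)-6-[(2R)-but-3-en-2-yl]-3-methyl-1,2-dioxan-3-yl]ethan-1-ol | C=C[C@@H](C)[C@@H]1CC[C@@](C)(CCO)OO1 | intermediate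
20 | ozonide of 19: 1,2,4-trioxolane in place of the vinyl group (epimers at the trioxolane CH) | C1OC(OO1)[C@@H](C)[C@@H]2CC[C@@](C)(CCO)OO2 | intermediate (not isolated)
21 | (2S)-2-[(3S,6S)-6-(2-hydroxyethyl)-6-methyl-1,2-dioxan-3-yl]propanal | O=C[C@@H](C)[C@@H]1CC[C@@](C)(CCO)OO1 | intermediate (not isolated)
22 | (2S)-2-[(3S,6S)-6-(2-hydroxyethyl)-6-methyl-1,2-dioxan-3-yl]propanoic acid | OC(=O)[C@@H](C)[C@@H]1CC[C@@](C)(CCO)OO1 | intermediate
23 | methyl (2S)-2-[(3S,6S)-6-(2-hydroxyethyl)-6-methyl-1,2-dioxan-3-yl]propanoate | COC(=O)[C@@H](C)[C@@H]1CC[C@@](C)(CCO)OO1 | intermediate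
24 | methyl (2S)-2-[(3S,6S)-6-methyl-6-(2-oxoethyl)-1,2-dioxan-3-yl]propanoate | COC(=O)[C@@H](C)[C@@H]1CC[C@@](C)(CC=O)OO1 | intermediate
25 | methyl (2S)-2-[(3S,6S)-6-(3-methoxyprop-2-en-1-yl)-6-methyl-1,2-dioxan-3-yl]propanoate (E/Z mixture) | COC(=O)[C@@H](C)[C@@H]1CC[C@@](C)(CC=COC)OO1 | intermediate (not isolated)
26 | methyl (2S)-2-[(3S,6S)-6-methyl-6-(3-oxopropyl)-1,2-dioxan-3-yl]propanoate | COC(=O)[C@@H](C)[C@@H]1CC[C@@](C)(CCC=O)OO1 | intermediate
27 | methyl (2S)-2-[(3S,6R)-6-methyl-6-[(3E)-4-methyl-5-oxopent-3-en-1-yl]-1,2-dioxan-3-yl]propanoate | COC(=O)[C@@H](C)[C@@H]1CC[C@@](C)(CC/C=C(\C)C=O)OO1 | intermediate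
28 | methyl (2S)-2-[(3S,6R)-6-methyl-6-[(3E)-4-methylhexa-3,5-dien-1-yl]-1,2-dioxan-3-yl]propanoate (fragment 2) | COC(=O)[C@@H](C)[C@@H]1CC[C@@](C)(CC/C=C(\C)C=C)OO1 | intermediate
29 | methyl (2S)-2-[(3S,6R)-6-[(3E)-6-(9-borabicyclo[3.3.1]nonan-9-yl)-4-methylhex-3-en-1-yl]-6-methyl-1,2-dioxan-3-yl]propanoate | COC(=O)[C@@H](C)[C@@H]1CC[C@@](C)(CC/C=C(\C)CCB2C3CCCC2CCC3)OO1 | intermediate (not isolated)
30 | methyl (2S)-2-[(3S,6R)-6-[(3E)-6-(3-hydroxy-2,6,6-trimethylcyclohex-1-en-1-yl)-4-methylhex-3-en-1-yl]-6-methyl-1,2-dioxan-3-yl]propanoate (both carbinol epimers) | COC(=O)[C@@H](C)[C@@H]1CC[C@@](C)(CC/C=C(\C)CCC2=C(C)C(O)CCC2(C)C)OO1 | intermediate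
31 | methyl (2S)-2-[(3S,6R)-6-methyl-6-[(3E)-4-methyl-6-(2,6,6-trimethyl-3-oxocyclohex-1-en-1-yl)hex-3-en-1-yl]-1,2-dioxan-3-yl]propanoate | COC(=O)[C@@H](C)[C@@H]1CC[C@@](C)(CC/C=C(\C)CCC2=C(C)C(=O)CCC2(C)C)OO1 | target

## Step count and risks

Total step count: 19 (4 for fragment 1, 13 for fragment 2, 2 after the union). Longest linear sequence: 15 steps (steps 5–19, from (R)-linalool).

**Step 18 (key step).** Transfer of the primary alkyl group from boron to the cyclohexenyl-palladium intermediate may be slower than protodepalladation or than reduction of the aldehyde by the borane. The O–O bond may also be cleaved by phosphine-ligated zerovalent palladium, or closure may leak into the exo mode. The fallback sets out from 28 (through its borane 29) and comes back at 30; the ring is made beforehand and joined by a B-alkyl Suzuki–Miyaura coupling. Commercial 2,6,6-trimethylcyclohex-2-en-1-one (CC1=CCCC(C)(C)C1=O) is β-borylated (B2pin2, CuCl, NaOt-Bu, MeOH) to 2,6,6-trimethyl-3-(4,4,5,5-tetramethyl-1,3,2-dioxaborolan-2-yl)cyclohexan-1-one F1. Oxidation with NaBO3 gives 3-hydroxy-2,6,6-trimethylcyclohexan-1-one F2, and silylation (TBSCl, imidazole) gives 3-[(tert-butyldimethylsilyl)oxy]-2,6,6-trimethylcyclohexan-1-one F3. Enolisation, possible only towards C2 (KN(SiMe3)2, PhNTf2, −78 °C), gives 3-[(tert-butyldimethylsilyl)oxy]-2,6,6-trimethylcyclohex-1-en-1-yl trifluoromethanesulfonate F4. Coupling of 29 with F4 (PdCl2(dppf), AsPh3, Cs2CO3, DMF/THF/H2O, rt) should give the silyl ether of 30 F5, and Bu4NF releases 30.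

**Step 10.** The tertiary C–O bond may ionise before the peroxide attacks, which would erode the configuration at dioxane C6, or the oxetane may be opened by adventitious water to the diol. The fallback sets out from 17 and comes back at 19; the order of the two C–O bond formations is reversed so that the tertiary carbon is attacked intramolecularly. Displacement of the mesylate of 17 with H2O2/KOH (SN2, inversion) gives (3R,4S)-3-methyl-6-[(2R)-2-methyloxetan-2-yl]hex-1-en-4-yl hydroperoxide F6. Me3SiOTf-promoted 6-exo opening of the oxetane by the tethered hydroperoxide, which can only take place from the back side of the tertiary carbon, then gives 19.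

**Step 11.** E2 elimination of the secondary mesylate, or base-induced Kornblum–DeLaMare-type fragmentation of the secondary peroxide once formed, may compete with the 6-exo-tet closure. The fallback sets out from 14 and comes back at 23; the ring is closed by conjugate addition instead of substitution, and steps 8, 9, 12 and 13 are then not needed. Wittig olefination of 14 with methyl 2-(triphenylphosphoranylidene)propanoate gives methyl (2E)-2-methyl-5-[(2R)-2-methyloxetan-2-yl]pent-2-enoate F7. Perhydrolysis as in step 10 gives methyl (2E,6S)-6-hydroperoxy-8-hydroxy-2,6-dimethyloct-2-enoate F8. Amine-catalysed intramolecular oxa-Michael addition (Et2NH, CF3CH2OH) should then give 23 together with its diastereomers at C2 and dioxane C3, from which 23 has to be separated by HPLC.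

Further compounds
F1 | step 18 | 2,6,6-trimethyl-3-(4,4,5,5-tetramethyl-1,3,2-dioxaborolan-2-yl)cyclohexan-1-one | CC1C(CCC(C)(C)C1=O)B1OC(C)(C)C(C)(C)O1
F2 | step 18 | 3-hydroxy-2,6,6-trimethylcyclohexan-1-one | CC1C(O)CCC(C)(C)C1=O
F3 | step 18 | 3-[(tert-butyldimethylsilyl)oxy]-2,6,6-trimethylcyclohexan-1-one | CC1C(CCC(C)(C)C1=O)O[Si](C)(C)C(C)(C)C
F4 | step 18 | 3-[(tert-butyldimethylsilyl)oxy]-2,6,6-trimethylcyclohex-1-en-1-yl trifluoromethanesulfonate | CC1=C(OS(=O)(=O)C(F)(F)F)C(C)(C)CCC1O[Si](C)(C)C(C)(C)C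
F5 | step 18 | methyl (2S)-2-[(3S,6R)-6-[(3E)-6-{3-[(tert-butyldimethylsilyl)oxy]-2,6,6-trimethylcyclohex-1-en-1-yl}-4-methylhex-3-en-1-yl]-6-methyl-1,2-dioxan-3-yl]propanoate | COC(=O)[C@@H](C)[C@@H]1CC[C@@](C)(CC/C=C(\C)CCC2=C(C)C(O[Si](C)(C)C(C)(C)C)CCC2(C)C)OO1
F6 | step 10 | (3R,4S)-3-methyl-6-[(2R)-2-methyloxetan-2-yl]hex-1-en-4-yl hydroperoxide | C=C[C@@H](C)[C@@H](OO)CC[C@]1(C)CCO1
F7 | step 11 | methyl (2E)-2-methyl-5-[(2R)-2-methyloxetan-2-yl]pent-2-enoate | COC(=O)/C(C)=C/CC[C@]1(C)CCO1
F8 | step 11 | methyl (2E,6S)-6-hydroperoxy-8-hydroxy-2,6-dimethyloct-2-enoate | COC(=O)/C(C)=C/CC[C@](C)(OO)CCO
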